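## The problem

The target 37 is a seven-membered α,β-unsaturated lactone. Its ring atoms are numbered O1, C2 (carbonyl), C3=C4, C5, C6 and C7. C3 carries a (Z)-5-acetoxy-4-methylpent-3-enyl chain (C1''–C5''). The fully substituted C7 carries a methyl group and a (1R,4Z)-1,6-dihydroxy-4-methylhex-4-enyl chain (C1'–C6').

Only two stereocentres exist, and they are adjacent: the O-acylated quaternary C7 (R) and the secondary carbinol C1' (R). No third centre is available to relay from, so the pair must be set together, by reagent control or by a stereospecific event. Once set, it controls nothing else.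

The two side-chain alkenes are both Z and trisubstituted but of different pattern: the methyl sits on the carbon bearing CH2O in the C3 chain and on the inner carbon in the C7 chain. Each therefore needs its own stereospecific construction. The three hydroxyls must end differentiated as one primary allylic acetate, one free primary allylic alcohol and one free secondary alcohol.

The fragile groups are:
- the allylic acetate, which is ionised by zerovalent palladium and cleaved by base or hydride;
- the ε-lactone and its enoate, which are open to nucleophiles;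
- the three alkenes, which do not tolerate peracid or bromine.

Closing a seven-membered lactone by acylating a hindered tertiary alcohol is slow, so a route that avoids forming the ring by cyclisation is attractive. The enabling feature is that O1 lies between the C2 carbonyl and the fully substituted C7. This is the pattern left when one oxygen atom is inserted beside the quaternary α-carbon of a 2,2-disubstituted cyclohexanone. That ketone, with its α-quaternary centre and β-hydroxyl, is in turn the signature of a semipinacol ring expansion of an epoxy cyclopentanol.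

## Retrosynthesis

**Endgame (no skeletal bond).** Target 37 is traced to bis-silyl ether 36, to alcohol 35, and to PMB ether 34. The acetate is placed last so that it never meets zerovalent palladium, an organozinc or a base. The PMB group is orthogonal to the two silyl ethers, and when 35 is acetylated it has a single free hydroxyl. The forward steps need only clean oxidative debenzylation, acylation and a buffered fluoride deprotection.

**C3'–C4' bond.** Cutting 34 here gives primary iodide 32 and (Z)-alkenyl iodide 31, joined forward by an sp3–sp2 Negishi coupling. A Wittig or Horner–Wadsworth–Emmons approach to C4'=C5' would give E/Z mixtures. Alkenyl iodide 31 carries the geometry in from but-2-yn-1-ol 28 through iodoalkenol 30. Iodide 32 is traced to chloride 27; the chlorine is a latent iodide that survives every step before it.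

**C3–C1'' bond.** Cutting 27 gives α-bromo enoate 17 and homoallylic iodide 25 (as its zinc reagent 26). Alkylating the lactone enolate and then dehydrogenating would leave the position of the new double bond ambiguous; coupling at a preformed C3=C4 does not. Iodide 25 is prepared in four steps from prop-2-yn-1-ol 18, through (Z)-iodoalkenol 20, PMB ether 21, oxirane 22 and alcohol 24. The coupling must be faster than β-hydride elimination and must leave the chloride alone.

**C3 functionalisation.** Bromide 17 comes from enoate 15, and 15 from saturated lactone 11, by bromination–dehydrobromination and selenoxide dehydrogenation. Both must be done before any side-chain alkene is present, which fixes the order of events.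

**C2–O1 and O1–C7 (key cut).** Removing O1 from 11 gives cyclohexanone 10. No other disconnection of the lactone avoids a seven-membered cyclisation. The precursor is a simple carbocycle with no alkene. The forward Baeyer–Villiger oxidation must make the quaternary carbon migrate, with retention.

**Ring bond to the quaternary carbon.** Ketone 10 is the silyl ether of β-hydroxy ketone 9. Reconnecting the ring carbon of 9 to the carbonyl carbon gives epoxy cyclopentanol 8. One semipinacol shift then creates the quaternary centre and keeps the carbinol, so both stereocentres come from a single epoxide.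

**Epoxide and carbon skeleton.** Epoxide 8 comes from (E)-allylic alcohol 7 by reagent-controlled epoxidation. Alcohol 7 comes from cyclopentanone 5 and alkenyl iodide 4. Iodide 4 is made from 5-chloropent-2-yne 2, and 2 from pent-3-yn-1-ol 1. The E geometry of 4 fixes the relative configuration; the epoxidation catalyst fixes the absolute one.

## Roads not taken

**Alternative 1: ring-closing metathesis at C3=C4.** The cut is the ring alkene. Diene ester A2, the 2-alkylacrylate of the C7 tertiary alcohol bearing a but-3-enyl chain, would be closed to A1 with the second-generation Hoveyda–Grubbs catalyst, RuCl2(H2IMes)(=CH–C6H4-2-O-i-Pr), with loss of ethylene.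
- Merits: it is more convergent than the chosen plan. The C3 chain arrives inside the acrylic acid, the acetate can be present from the start, and the C7/C1' pair could come from one dihydroxylation of an open-chain trisubstituted alkene. Its longest linear sequence would probably be shorter than fifteen steps.
- Weak points: the hindered tertiary alcohol must be acylated with an α-substituted acrylic acid. The closure must form a trisubstituted alkene from an electron-poor 1,1-disubstituted one, inside a seven-membered lactone whose ester prefers the conformation that holds the two alkenes apart. Oligomerisation and high catalyst loading are the likely cost.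
- Comparison: the chosen plan sets against this a ring that arrives ready-made from cyclopentanone by two ring expansions, neither of which depends on ring-closure entropy or on acylating a tertiary oxygen.

**Alternative 2: carbonylative lactonisation.** The cut removes C2 as carbon monoxide. (Z)-Alkenyl iodide A4, with a free C7 hydroxyl, would be carbonylated with Pd(PPh3)4, CO and Et3N, and the acylpalladium captured by the tertiary alcohol to give A3. A3 has the same constitution as 34 of the chosen route.
- Merits: both side chains and the C3=C4 geometry are built in the open chain. No selenium or bromine chemistry is needed on the lactone, and the allylic oxygen is sensibly kept as a PMB ether. It would reach the level of 34 in fewer linear steps.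
- Weak points: an acylpalladium must be trapped by a hindered tertiary hydroxyl through a seven-membered transition state, in competition with reduction and intermolecular acylation. The trisubstituted (Z)-alkenyl iodide of A4 needs a stereoselective synthesis of its own.
- Comparison: the chosen plan spends five steps after the lactone (steps 8, 9, 14, 17 and 18) but forms the ring by a reaction with deep precedent.

**Alternative 3: stereoinvertive epoxy-acid cyclisation.** The cut is O1–C7. Epoxy acid A6 would cyclise under catalytic camphorsulfonic acid, the carboxyl attacking the tertiary epoxide carbon from the rear to give A5 and free the C1' hydroxyl.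
- Merits: it has the shortest endgame and the fewest protecting groups. C1'–OH needs none, the acetate is in place, and one desilylation remains.
- Weak points: opening at a tertiary carbon under acid has ionisation character, so inversion can erode, and hydride shift or elimination can outrun a seven-membered closure. The epoxide must also be placed on one of four alkenes.
- Comparison: the chosen plan faces a related question in step 5. There, however, the migrating bond sits in the same molecule, antiperiplanar to the breaking C–O bond, and only a 1,2-shift is needed. The subsequent oxygen insertion transfers C7 with retention.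

Key step: step 7

Remark on the chemistry: the facial sense of the epoxidation in step 4 is assumed to follow the spiro transition-state model established for trans-disubstituted and trisubstituted alkenes.

## Route

Step 1
Reactants: 1 pent-3-yn-1-ol
Product: 2 5-chloropent-2-yne
Conditions: SOCl2, pyridine, CH2Cl2, 0 °C → reflux
Reagents that add atoms: thionyl chloride, ClS(Cl)=O
Why: Chlorodehydroxylation of a primary alcohol through the chlorosulfite with SN2 attack by chloride; the chloride is inert to all later reagents and serves as the latent iodide for step 17.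

Step 2
Reactants: 2 5-chloropent-2-yne
Product: 4 (2E)-5-chloro-2-iodopent-2-ene, via alkenylzirconocene chloride 3 (not isolated)
Conditions: Cp2Zr(H)Cl (1.5 equiv), THF, 50 °C; then I2, 0 °C
Reagents that add atoms: iodine, II
Why: Hydrozirconation (syn addition of Zr–H) of a 2-alkyne; with excess hydride and warming the regioisomers equilibrate so that zirconium should settle on the less hindered methyl-bearing carbon, and iodinolysis with retention gives the (E)-2-iodoalkene.

Step 3
Reactants: 4 (2E)-5-chloro-2-iodopent-2-ene; 5 cyclopentanone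
Product: 7 1-[(2E)-5-chloropent-2-en-2-yl]cyclopentan-1-ol, via alkenyllithium 6 (not isolated)
Conditions: t-BuLi (2.1 equiv), Et2O, −78 °C; then 5, −78 → 0 °C
Reagents that add atoms: none
Why: Iodine–lithium exchange with retention of alkene geometry followed by 1,2-addition to the ketone; a primary alkyl chloride does not exchange or alkylate at −78 °C.

Step 4
Reactants: 7 1-[(2E)-5-chloropent-2-en-2-yl]cyclopentan-1-ol
Product: 8 1-[(2S,3R)-3-(2-chloroethyl)-2-methyloxiran-2-yl]cyclopentan-1-ol
Conditions: D-fructose-derived Shi ketone (30 mol%), KHSO5 (as Oxone), K2CO3, Bu4NHSO4, MeCN–CH2(OMe)2–aq Na2B4O7 buffer, 0 °C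
Reagents that add atoms: potassium peroxymonosulfate, [K+].[O-]S(=O)(=O)OO
Why: Shi epoxidation of a trisubstituted hydroxyalkene by a chiral dioxirane; the spiro transition state, with the vinylic hydrogen in the hindered quadrant, should deliver oxygen to the face that gives the (2S,3R)-epoxide, and the E geometry fixes the trans relation of carbinol carbon and chloroethyl group.

Step 5
Reactants: 8 1-[(2S,3R)-3-(2-chloroethyl)-2-methyloxiran-2-yl]cyclopentan-1-ol
Product: 9 (2R)-2-[(1R)-3-chloro-1-hydroxypropyl]-2-methylcyclohexan-1-one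
Conditions: BF3·OEt2 (0.3 equiv), CH2Cl2, −78 °C
Reagents that add atoms: none
Why: Semipinacol rearrangement of a 2,3-epoxy alcohol: the Lewis acid opens the epoxide at its tertiary carbon while a ring C–C bond of the carbinol migrates anti to the departing oxygen, so the new quaternary centre forms with inversion and the carbinol carbon keeps its configuration, translating (2S,3R) into (2R,1'R); the two ring bonds that can migrate are equivalent by symmetry.

Step 6
Reactants: 9 (2R)-2-[(1R)-3-chloro-1-hydroxypropyl]-2-methylcyclohexan-1-one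
Product: 10 (2R)-2-[(1R)-3-chloro-1-(triethylsilyloxy)propyl]-2-methylcyclohexan-1-one
Conditions: Et3SiOTf, 2,6-lutidine, CH2Cl2, −78 °C
Reagents that add atoms: triethylsilyl trifluoromethanesulfonate, CC[Si](CC)(CC)OS(=O)(=O)C(F)(F)F
Why: Silylation of a hindered secondary alcohol with a silyl triflate; it removes the retro-aldol pathway and protects the hydroxyl for the enolate and organozinc chemistry to come.

Step 7
Reactants: 10 (2R)-2-[(1R)-3-chloro-1-(triethylsilyloxy)propyl]-2-methylcyclohexan-1-one
Product: 11 (7R)-7-[(1R)-3-chloro-1-(triethylsilyloxy)propyl]-7-methyloxepan-2-one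
Conditions: mCPBA, NaHCO3, CH2Cl2, 0 °C → rt
Reagents that add atoms: 3-chloroperoxybenzoic acid, OOC(=O)c1cccc(Cl)c1
Why: The peracid adds to the ketone carbonyl to give the tetrahedral Criegee adduct, and the bond from the carbonyl carbon to the quaternary carbon, antiperiplanar to the O–O bond, shifts to oxygen as 3-chlorobenzoate leaves, forming C2–O1 and O1–C7. This is the Baeyer–Villiger oxidation of a 2,2-disubstituted cyclohexanone, a known reaction type in which the more substituted carbon migrates. The seven-membered ring is not closed by cyclisation: the six-membered carbocycle grows by one atom through a 1,2-shift, so no ring-closure mode applies. No stereocentre is created; the migrating carbon moves with retention, so (2R) of the ketone becomes (7R) of the lactone and C1' is a spectator. The selectivity required is migration of the quaternary carbon in preference to the ring methylene, and the higher migratory aptitude of the fully substituted carbon should secure it. The substrate holds no alkene, so the peracid has no competing site, and the hydrogencarbonate buffer shields the silyl ether from 3-chlorobenzoic acid.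

Step 8
Reactants: 11 (7R)-7-[(1R)-3-chloro-1-(triethylsilyloxy)propyl]-7-methyloxepan-2-one
Product: 15 (7R)-7-[(1R)-3-chloro-1-(triethylsilyloxy)propyl]-7-methyl-6,7-dihydro-5H-oxepin-2-one, via lithium enolate 12 (not isolated), via α-phenylselanyl lactone 13 (not isolated), via selenoxide 14 (not isolated)
Conditions: LiN(i-Pr)2, THF, −78 °C; PhSeBr, −78 °C; then H2O2 (30% aq), pyridine, CH2Cl2, 0 °C → rt
Reagents that add atoms: none
Why: Selenoxide dehydrogenation: the lactone enolate is selenenylated at C3, the selenide is oxidised, and syn elimination towards C4, the only β-hydrogens, gives the endocyclic enoate.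

Step 9
Reactants: 15 (7R)-7-[(1R)-3-chloro-1-(triethylsilyloxy)propyl]-7-methyl-6,7-dihydro-5H-oxepin-2-one
Product: 17 (7R)-3-bromo-7-[(1R)-3-chloro-1-(triethylsilyloxy)propyl]-7-methyl-6,7-dihydro-5H-oxepin-2-one, via 3,4-dibromolactone 16 (not isolated)
Conditions: Br2, CH2Cl2, 0 °C; then Et3N, 0 °C → rt
Reagents that add atoms: bromine, BrBr
Why: Bromine addition to the enoate followed by E1cB loss of HBr (acidic C3–H, C4 bromide) gives the α-bromo enoate, the usual entry to 2-haloenoates for cross-coupling; no other alkene is present to compete.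

Step 10
Reactants: 18 prop-2-yn-1-ol
Product: 20 (2Z)-3-iodo-2-methylprop-2-en-1-ol, via cyclic alkenylmagnesium alkoxide 19 (not isolated)
Conditions: MeMgBr (2.5 equiv), CuI (10 mol%), THF, −10 °C → rt; then I2, −10 → 0 °C
Reagents that add atoms: methylmagnesium bromide, C[Mg]Br; iodine, II
Why: Copper-catalysed anti-carbomagnesiation of a propargylic alkoxide: methyl is delivered to C2 and magnesium to C3 within a five-membered chelate, and iodinolysis with retention gives the iodide cis to the hydroxymethyl group.

Step 11
Reactants: 20 (2Z)-3-iodo-2-methylprop-2-en-1-ol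
Product: 21 1-({[(2Z)-3-iodo-2-methylprop-2-en-1-yl]oxy}methyl)-4-methoxybenzene
Conditions: NaH, 4-MeOC6H4CH2Cl, Bu4NI (cat.), THF–DMF, 0 °C → rt
Reagents that add atoms: 4-methoxybenzyl chloride, COc1ccc(CCl)cc1
Why: Williamson etherification; the PMB ether tolerates organolithium, organozinc and zerovalent palladium chemistry and can later be removed oxidatively beside silyl ethers.

Step 12
Reactants: 21 1-({[(2Z)-3-iodo-2-methylprop-2-en-1-yl]oxy}methyl)-4-methoxybenzene; 22 oxirane
Product: 24 (3Z)-5-[(4-methoxyphenyl)methoxy]-4-methylpent-3-en-1-ol, via alkenyllithium 23 (not isolated)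
Conditions: t-BuLi (2.1 equiv), Et2O, −78 °C; then 22 (excess), −78 → 0 °C
Reagents that add atoms: none
Why: Iodine–lithium exchange with retention followed by SN2 opening of oxirane by the alkenyllithium adds the hydroxyethyl unit and keeps the Z geometry.

Step 13
Reactants: 24 (3Z)-5-[(4-methoxyphenyl)methoxy]-4-methylpent-3-en-1-ol
Product: 25 1-({[(2Z)-5-iodo-2-methylpent-2-en-1-yl]oxy}methyl)-4-methoxybenzene
Conditions: I2, PPh3, imidazole, CH2Cl2, 0 °C → rt
Reagents that add atoms: iodine, II
Why: Appel-type iodination of a primary alcohol through the alkoxyphosphonium ion with SN2 displacement by iodide.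

Step 14
Reactants: 25 1-({[(2Z)-5-iodo-2-methylpent-2-en-1-yl]oxy}methyl)-4-methoxybenzene; 17 (7R)-3-bromo-7-[(1R)-3-chloro-1-(triethylsilyloxy)propyl]-7-methyl-6,7-dihydro-5H-oxepin-2-one
Product: 27 (7R)-7-[(1R)-3-chloro-1-(triethylsilyloxy)propyl]-3-[(3Z)-5-(4-methoxybenzyloxy)-4-methylpent-3-en-1-yl]-7-methyl-6,7-dihydro-5H-oxepin-2-one, via alkylzinc iodide 26 (not isolated)
Conditions: Zn (activated with BrCH2CH2Br and Me3SiCl), LiCl, THF, 40 °C; then 17, Pd(dppf)Cl2 (5 mol%), THF, rt → 50 °C
Reagents that add atoms: none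
Why: Negishi coupling: zinc inserts into the primary iodide and the alkylzinc iodide is coupled sp3–sp2 with the α-bromo enoate; the wide-bite-angle diphosphine favours reductive elimination over β-hydride elimination, and the alkyl chloride, silyl ether and lactone are inert to alkylzinc halides.

Step 15
Reactants: 28 but-2-yn-1-ol
Product: 30 (2Z)-3-iodobut-2-en-1-ol, via cyclic alkenylalanate 29 (not isolated)
Conditions: NaAlH2(OCH2CH2OMe)2, THF, 0 °C → rt; then I2, −78 → 0 °C
Reagents that add atoms: iodine, II
Why: Hydroxyl-directed trans-hydroalumination of a propargylic alcohol places aluminium on C3 in a five-membered alanate, and iodinolysis with retention gives the iodide cis to the hydroxymethyl group.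

Step 16
Reactants: 30 (2Z)-3-iodobut-2-en-1-ol
Product: 31 tert-butyl{[(2Z)-3-iodobut-2-en-1-yl]oxy}dimethylsilane
Conditions: t-BuMe2SiCl, imidazole, CH2Cl2, rt
Reagents that add atoms: tert-butyldimethylsilyl chloride, CC(C)(C)[Si](C)(C)Cl
Why: Standard silylation of a primary alcohol; the silyl ether is orthogonal to the PMB ether of the other chain.

Step 17
Reactants: 27 (7R)-7-[(1R)-3-chloro-1-(triethylsilyloxy)propyl]-3-[(3Z)-5-(4-methoxybenzyloxy)-4-methylpent-3-en-1-yl]-7-methyl-6,7-dihydro-5H-oxepin-2-one
Product: 32 (7R)-7-[(1R)-3-iodo-1-(triethylsilyloxy)propyl]-3-[(3Z)-5-(4-methoxybenzyloxy)-4-methylpent-3-en-1-yl]-7-methyl-6,7-dihydro-5H-oxepin-2-one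
Conditions: NaI, acetone, reflux
Reagents that add atoms: sodium iodide, [Na+].[I-]
Why: Finkelstein halide exchange (SN2) driven by precipitation of NaCl; the iodide is unveiled only after every step that an alkyl iodide would not survive.

Step 18
Reactants: 32 (7R)-7-[(1R)-3-iodo-1-(triethylsilyloxy)propyl]-3-[(3Z)-5-(4-methoxybenzyloxy)-4-methylpent-3-en-1-yl]-7-methyl-6,7-dihydro-5H-oxepin-2-one; 31 tert-butyl{[(2Z)-3-iodobut-2-en-1-yl]oxy}dimethylsilane
Product: 34 (7R)-7-[(1R,4Z)-6-(tert-butyldimethylsilyloxy)-4-methyl-1-(triethylsilyloxy)hex-4-en-1-yl]-3-[(3Z)-5-(4-methoxybenzyloxy)-4-methylpent-3-en-1-yl]-7-methyl-6,7-dihydro-5H-oxepin-2-one, via alkylzinc iodide 33 (not isolated)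
Conditions: Zn (activated with BrCH2CH2Br and Me3SiCl), LiCl, THF, 40 °C; then 31, Pd(dppf)Cl2 (5 mol%), THF, rt → 45 °C
Reagents that add atoms: none
Why: Negishi coupling: zinc insertion into the primary iodide and palladium-catalysed coupling with the alkenyl iodide with retention of its geometry complete the C7 chain; alkylzinc iodides do not add to the lactone or the enoate, and the silyl-protected C1' oxygen cannot quench the reagent.

Step 19
Reactants: 34 (7R)-7-[(1R,4Z)-6-(tert-butyldimethylsilyloxy)-4-methyl-1-(triethylsilyloxy)hex-4-en-1-yl]-3-[(3Z)-5-(4-methoxybenzyloxy)-4-methylpent-3-en-1-yl]-7-methyl-6,7-dihydro-5H-oxepin-2-one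
Product: 35 (7R)-7-[(1R,4Z)-6-(tert-butyldimethylsilyloxy)-4-methyl-1-(triethylsilyloxy)hex-4-en-1-yl]-3-[(3Z)-5-hydroxy-4-methylpent-3-en-1-yl]-7-methyl-6,7-dihydro-5H-oxepin-2-one
Conditions: DDQ, CH2Cl2–pH 7 phosphate buffer, 0 °C
Reagents that add atoms: none
Why: Oxidative cleavage of the PMB ether (hydride abstraction by the quinone, hydrolysis of the oxocarbenium ion); buffered conditions leave both silyl ethers and the alkenes untouched.

Step 20
Reactants: 35 (7R)-7-[(1R,4Z)-6-(tert-butyldimethylsilyloxy)-4-methyl-1-(triethylsilyloxy)hex-4-en-1-yl]-3-[(3Z)-5-hydroxy-4-methylpent-3-en-1-yl]-7-methyl-6,7-dihydro-5H-oxepin-2-one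
Product: 36 (2Z)-5-{(7R)-7-[(1R,4Z)-6-(tert-butyldimethylsilyloxy)-4-methyl-1-(triethylsilyloxy)hex-4-en-1-yl]-7-methyl-2-oxo-6,7-dihydro-5H-oxepin-3-yl}-2-methylpent-2-en-1-yl acetate
Conditions: Ac2O, pyridine, DMAP (cat.), CH2Cl2, 0 °C
Reagents that add atoms: acetic anhydride, CC(=O)OC(C)=O
Why: Acylation of the only free hydroxyl; it is placed after both palladium steps so that no allylic acetate meets zerovalent palladium.

Step 21
Reactants: 36 (2Z)-5-{(7R)-7-[(1R,4Z)-6-(tert-butyldimethylsilyloxy)-4-methyl-1-(triethylsilyloxy)hex-4-en-1-yl]-7-methyl-2-oxo-6,7-dihydro-5H-oxepin-3-yl}-2-methylpent-2-en-1-yl acetate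
Product: 37 (2Z)-5-{(7R)-7-[(1R,4Z)-1,6-dihydroxy-4-methylhex-4-en-1-yl]-7-methyl-2-oxo-6,7-dihydro-5H-oxepin-3-yl}-2-methylpent-2-en-1-yl acetate
Conditions: HF·pyridine, pyridine, THF, 0 °C → rt
Reagents that add atoms: none
Why: Fluoride-mediated cleavage of the primary tert-butyldimethylsilyl and secondary triethylsilyl ethers under buffered, mildly acidic conditions that should leave the acetate, the lactone and both Z alkenes intact.

## Compound list

1 | pent-3-yn-1-ol | CC#CCCO | starting material
2 | 5-chloropent-2-yne | CC#CCCCl | intermediate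
3 | chloro[(2E)-5-chloropent-2-en-2-yl]bis(cyclopentadienyl)zirconium | C/C(=C\CCCl)[Zr](Cl)(C1C=CC=C1)C1C=CC=C1 | intermediate
4 | (2E)-5-chloro-2-iodopent-2-ene | C/C(I)=C\CCCl | intermediate
5 | cyclopentanone | O=C1CCCC1 | starting material
6 | [(2Z)-5-chloropent-2-en-2-yl]lithium (lithium cis to the vinylic hydrogen) | C/C([Li])=C\CCCl | intermediate
7 | 1-[(2E)-5-chloropent-2-en-2-yl]cyclopentan-1-ol | OC1(CCCC1)/C(C)=C/CCCl | intermediate
8 | 1-[(2S,3R)-3-(2-chloroethyl)-2-methyloxiran-2-yl]cyclopentan-1-ol | OC1(CCCC1)[C@@]2(C)O[C@@H]2CCCl | intermediate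
9 | (2R)-2-[(1R)-3-chloro-1-hydroxypropyl]-2-methylcyclohexan-1-one | C1CCC[C@](C)([C@H](O)CCCl)C1=O | intermediate
10 | (2R)-2-[(1R)-3-chloro-1-(triethylsilyloxy)propyl]-2-methylcyclohexan-1-one | C1CCC[C@](C)([C@H](O[Si](CC)(CC)CC)CCCl)C1=O | intermediate
11 | (7R)-7-[(1R)-3-chloro-1-(triethylsilyloxy)propyl]-7-methyloxepan-2-one | C1CCC[C@](C)([C@H](O[Si](CC)(CC)CC)CCCl)OC1=O | intermediate
12 | lithium enolate of 11 (lithium (7R)-7-[(1R)-3-chloro-1-(triethylsilyloxy)propyl]-7-methyl-4,5,6,7-tetrahydrooxepin-2-olate) | [Li]OC1=CCCC[C@](C)([C@H](O[Si](CC)(CC)CC)CCCl)O1 | intermediate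
13 | (7R)-7-[(1R)-3-chloro-1-(triethylsilyloxy)propyl]-7-methyl-3-(phenylselanyl)oxepan-2-one (C3 epimers) | c1ccccc1[Se]C1CCC[C@](C)([C@H](O[Si](CC)(CC)CC)CCCl)OC1=O | intermediate
14 | (7R)-7-[(1R)-3-chloro-1-(triethylsilyloxy)propyl]-7-methyl-3-(phenylseleninyl)oxepan-2-one (mixture at C3 and Se) | c1ccccc1[Se](=O)C1CCC[C@](C)([C@H](O[Si](CC)(CC)CC)CCCl)OC1=O | intermediate
15 | (7R)-7-[(1R)-3-chloro-1-(triethylsilyloxy)propyl]-7-methyl-6,7-dihydro-5H-oxepin-2-one | C1=CCC[C@](C)([C@H](O[Si](CC)(CC)CC)CCCl)OC1=O | intermediate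
16 | (7R)-3,4-dibromo-7-[(1R)-3-chloro-1-(triethylsilyloxy)propyl]-7-methyloxepan-2-one (trans-dibromide, diastereomers) | BrC1C(Br)CC[C@](C)([C@H](O[Si](CC)(CC)CC)CCCl)OC1=O | intermediate
17 | (7R)-3-bromo-7-[(1R)-3-chloro-1-(triethylsilyloxy)propyl]-7-methyl-6,7-dihydro-5H-oxepin-2-one | BrC1=CCC[C@](C)([C@H](O[Si](CC)(CC)CC)CCCl)OC1=O | intermediate
18 | prop-2-yn-1-ol | C#CCO | starting material
19 | 4-methyl-2,5-dihydro-1,2-oxamagnesole (cyclic alkenylmagnesium alkoxide) | CC1=C[Mg]OC1 | intermediate
20 | (2Z)-3-iodo-2-methylprop-2-en-1-ol | OC/C(C)=C\I | intermediate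
21 | 1-({[(2Z)-3-iodo-2-methylprop-2-en-1-yl]oxy}methyl)-4-methoxybenzene | COc1ccc(COC/C(C)=C\I)cc1 | intermediate
22 | oxirane | C1CO1 | starting material
23 | {(1Z)-3-[(4-methoxyphenyl)methoxy]-2-methylprop-1-en-1-yl}lithium | COc1ccc(COC/C(C)=C\[Li])cc1 | intermediate
24 | (3Z)-5-[(4-methoxyphenyl)methoxy]-4-methylpent-3-en-1-ol | COc1ccc(COC/C(C)=C\CCO)cc1 | intermediate
25 | 1-({[(2Z)-5-iodo-2-methylpent-2-en-1-yl]oxy}methyl)-4-methoxybenzene | COc1ccc(COC/C(C)=C\CCI)cc1 | intermediate
26 | {(3Z)-5-[(4-methoxyphenyl)methoxy]-4-methylpent-3-en-1-yl}zinc iodide | COc1ccc(COC/C(C)=C\CC[Zn]I)cc1 | intermediate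
27 | (7R)-7-[(1R)-3-chloro-1-(triethylsilyloxy)propyl]-3-[(3Z)-5-(4-methoxybenzyloxy)-4-methylpent-3-en-1-yl]-7-methyl-6,7-dihydro-5H-oxepin-2-one | COc1ccc(COC/C(C)=C\CCC2=CCC[C@](C)([C@H](O[Si](CC)(CC)CC)CCCl)OC2=O)cc1 | intermediate
28 | but-2-yn-1-ol | CC#CCO | starting material
29 | sodium 2,2-bis(2-methoxyethoxy)-3-methyl-2,5-dihydro-1,2-oxaluminol-2-uide (cyclic alkenylalanate) | C/C1=C/CO[Al-]1(OCCOC)OCCOC.[Na+] | intermediate
30 | (2Z)-3-iodobut-2-en-1-ol | C/C(I)=C/CO | intermediate
31 | tert-butyl{[(2Z)-3-iodobut-2-en-1-yl]oxy}dimethylsilane | C/C(I)=C/CO[Si](C)(C)C(C)(C)C | intermediate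
32 | (7R)-7-[(1R)-3-iodo-1-(triethylsilyloxy)propyl]-3-[(3Z)-5-(4-methoxybenzyloxy)-4-methylpent-3-en-1-yl]-7-methyl-6,7-dihydro-5H-oxepin-2-one | COc1ccc(COC/C(C)=C\CCC2=CCC[C@](C)([C@H](O[Si](CC)(CC)CC)CCI)OC2=O)cc1 | intermediate
33 | (7R)-7-[(1R)-3-(iodozincio)-1-(triethylsilyloxy)propyl]-3-[(3Z)-5-(4-methoxybenzyloxy)-4-methylpent-3-en-1-yl]-7-methyl-6,7-dihydro-5H-oxepin-2-one | COc1ccc(COC/C(C)=C\CCC2=CCC[C@](C)([C@H](O[Si](CC)(CC)CC)CC[Zn]I)OC2=O)cc1 | intermediate
34 | (7R)-7-[(1R,4Z)-6-(tert-butyldimethylsilyloxy)-4-methyl-1-(triethylsilyloxy)hex-4-en-1-yl]-3-[(3Z)-5-(4-methoxybenzyloxy)-4-methylpent-3-en-1-yl]-7-methyl-6,7-dihydro-5H-oxepin-2-one | COc1ccc(COC/C(C)=C\CCC2=CCC[C@](C)([C@H](O[Si](CC)(CC)CC)CC/C(C)=C\CO[Si](C)(C)C(C)(C)C)OC2=O)cc1 | intermediate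
35 | (7R)-7-[(1R,4Z)-6-(tert-butyldimethylsilyloxy)-4-methyl-1-(triethylsilyloxy)hex-4-en-1-yl]-3-[(3Z)-5-hydroxy-4-methylpent-3-en-1-yl]-7-methyl-6,7-dihydro-5H-oxepin-2-one | OC/C(C)=C\CCC1=CCC[C@](C)([C@H](O[Si](CC)(CC)CC)CC/C(C)=C\CO[Si](C)(C)C(C)(C)C)OC1=O | intermediate
36 | (2Z)-5-{(7R)-7-[(1R,4Z)-6-(tert-butyldimethylsilyloxy)-4-methyl-1-(triethylsilyloxy)hex-4-en-1-yl]-7-methyl-2-oxo-6,7-dihydro-5H-oxepin-3-yl}-2-methylpent-2-en-1-yl acetate | CC(=O)OC/C(C)=C\CCC1=CCC[C@](C)([C@H](O[Si](CC)(CC)CC)CC/C(C)=C\CO[Si](C)(C)C(C)(C)C)OC1=O | intermediate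
37 | (2Z)-5-{(7R)-7-[(1R,4Z)-1,6-dihydroxy-4-methylhex-4-en-1-yl]-7-methyl-2-oxo-6,7-dihydro-5H-oxepin-3-yl}-2-methylpent-2-en-1-yl acetate (CNP0286404.1) | CC(=O)OC/C(C)=C\CCC1=CCC[C@](C)([C@H](O)CC/C(C)=C\CO)OC1=O | target

## Step count and points of risk

Total: 21 steps. Longest linear sequence: 15 steps (steps 1–9, 14 and 17–21, from pent-3-yn-1-ol). The two side-chain reagents take four steps (10–13) and two steps (15–16).

**Step 7 (key step).** The likely failure is slow addition of the peracid to a carbonyl flanked by a quaternary carbon that carries a bulky silyloxyalkyl group. The electron-withdrawing β-silyloxy substituent could also allow some migration of the ring methylene.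
Fallback: set out from 9 and oxidise the unprotected β-hydroxy ketone with the same peracid. The free hydroxyl shields the carbonyl less and can hydrogen-bond the peracid and the Criegee adduct. This should give (7R)-7-[(1R)-3-chloro-1-hydroxypropyl]-7-methyloxepan-2-one F1, which is then silylated (Et3SiOTf, 2,6-lutidine) and rejoins the route at 11.

**Step 4.** The likely failure is poor facial selectivity or slow oxygen transfer, because the alkene is flanked by a fully substituted carbinol carbon that crowds the spiro transition state.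
Fallback: set out from 4 and move the asymmetric step to a primary allylic alcohol.
- Alkenyllithium 6, generated as in step 3, is trapped with paraformaldehyde to give (2E)-5-chloro-2-methylpent-2-en-1-ol F2.
- Sharpless asymmetric epoxidation (Ti(OiPr)4, D-(−)-diethyl tartrate, t-BuOOH, 4 Å sieves, CH2Cl2, −20 °C) should give [(2R,3R)-3-(2-chloroethyl)-2-methyloxiran-2-yl]methanol F3.
- Oxidation (RuCl3 cat., NaIO4) gives (2S,3R)-3-(2-chloroethyl)-2-methyloxirane-2-carboxylic acid F4, which is esterified (Me3SiCHN2) to methyl (2S,3R)-3-(2-chloroethyl)-2-methyloxirane-2-carboxylate F5.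
- Double addition of BrMg(CH2)4MgBr to the ester at −78 °C builds the cyclopentanol and returns to the route at 8.

**Step 14.** The likely failures are slow transmetalation to the hindered α-bromo enoate, with β-hydride elimination of the homoallylic alkylpalladium or reduction of the bromide taking over.
Fallback: set out from 21 and use a boron nucleophile.
- Suzuki vinylation (4,4,5,5-tetramethyl-2-vinyl-1,3,2-dioxaborolane, Pd(PPh3)4, aq K3PO4, THF) gives 1-methoxy-4-({[(2Z)-2-methylpenta-2,4-dien-1-yl]oxy}methyl)benzene F6.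
- 9-Borabicyclo[3.3.1]nonane adds to the terminal vinyl group to give 9-{(3Z)-5-[(4-methoxyphenyl)methoxy]-4-methylpent-3-en-1-yl}-9-borabicyclo[3.3.1]nonane F7.
- B-alkyl Suzuki–Miyaura coupling with 17 (Pd(dppf)Cl2, AsPh3, Cs2CO3, DMF–H2O, rt) returns to the route at 27.

**Step 18.** The likely failures are incomplete zinc insertion into the iodide of a densely functionalised intermediate, or protonation of the alkylzinc before it couples.
Fallback: set out from 31 and reverse the polarity.
- Iodine–magnesium exchange (i-PrMgCl·LiCl, THF, −20 °C) gives {(2Z)-4-(tert-butyldimethylsilyloxy)but-2-en-2-yl}magnesium chloride F8.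
- Transmetalation with ZnCl2 gives {(2Z)-4-(tert-butyldimethylsilyloxy)but-2-en-2-yl}zinc chloride F9.
- F9 is coupled with iodide 32 as the electrophile (Pd2(dba)3, P(c-C5H9)3, N-methylimidazole, THF–NMP, 80 °C; Negishi coupling of an unactivated alkyl iodide), returning to the route at 34.

**Step 2.** The likely failure is incomplete regiocontrol in the hydrozirconation, since methyl and chloroethyl differ little in size; a regioisomeric iodide would be hard to remove.
Fallback: set out from 5. The lithium acetylide of 4-chlorobut-1-yne (n-BuLi, THF, −78 °C) adds to cyclopentanone to give 1-(4-chlorobut-1-yn-1-yl)cyclopentan-1-ol F10. Hydroxyl-directed anti-carbomagnesiation (MeMgBr, CuI cat., THF) then places methyl on the carbinol-side alkyne carbon and magnesium on the distal one in a chelate, and protonation returns to the route at 7 with the same E geometry. Steps 1 and 2 are then no longer needed.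

## Further compounds

F1 | step 7 | (7R)-7-[(1R)-3-chloro-1-hydroxypropyl]-7-methyloxepan-2-one | C1CCC[C@](C)([C@H](O)CCCl)OC1=O
F2 | step 4 | (2E)-5-chloro-2-methylpent-2-en-1-ol | OC/C(C)=C/CCCl
F3 | step 4 | [(2R,3R)-3-(2-chloroethyl)-2-methyloxiran-2-yl]methanol | OC[C@@]1(C)O[C@@H]1CCCl
F4 | step 4 | (2S,3R)-3-(2-chloroethyl)-2-methyloxirane-2-carboxylic acid | OC(=O)[C@@]1(C)O[C@@H]1CCCl
F5 | step 4 | methyl (2S,3R)-3-(2-chloroethyl)-2-methyloxirane-2-carboxylate | COC(=O)[C@@]1(C)O[C@@H]1CCCl
F6 | step 14 | 1-methoxy-4-({[(2Z)-2-methylpenta-2,4-dien-1-yl]oxy}methyl)benzene | COc1ccc(COC/C(C)=C\C=C)cc1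
F7 | step 14 | 9-{(3Z)-5-[(4-methoxyphenyl)methoxy]-4-methylpent-3-en-1-yl}-9-borabicyclo[3.3.1]nonane | COc1ccc(COC/C(C)=C\CCB2C3CCCC2CCC3)cc1
F8 | step 18 | {(2Z)-4-(tert-butyldimethylsilyloxy)but-2-en-2-yl}magnesium chloride | C/C([Mg]Cl)=C/CO[Si](C)(C)C(C)(C)C
F9 | step 18 | {(2Z)-4-(tert-butyldimethylsilyloxy)but-2-en-2-yl}zinc chloride | C/C([Zn]Cl)=C/CO[Si](C)(C)C(C)(C)C
F10 | step 2 | 1-(4-chlorobut-1-yn-1-yl)cyclopentan-1-ol | OC1(CCCC1)C#CCCCl
A1 | alternative 1 | (2Z)-5-{(7R)-7-[(1R,4Z)-6-(tert-butyldiphenylsilyloxy)-4-methyl-1-(triethylsilyloxy)hex-4-en-1-yl]-7-methyl-2-oxo-6,7-dihydro-5H-oxepin-3-yl}-2-methylpent-2-en-1-yl acetate | CC(=O)OC/C(C)=C\CCC1=CCC[C@](C)([C@H](O[Si](CC)(CC)CC)CC/C(C)=C\CO[Si](c2ccccc2)(c2ccccc2)C(C)(C)C)OC1=O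
A2 | alternative 1 | (5R,6R,9Z)-11-(tert-butyldiphenylsilyloxy)-5,9-dimethyl-6-(triethylsilyloxy)undeca-1,9-dien-5-yl (5Z)-7-acetoxy-6-methyl-2-methylidenehept-5-enoate | CC(=O)OC/C(C)=C\CCC(=C)C(=O)O[C@](C)(CCC=C)[C@H](O[Si](CC)(CC)CC)CC/C(C)=C\CO[Si](c1ccccc1)(c1ccccc1)C(C)(C)C
A3 | alternative 2 | (7R)-7-[(1R,4Z)-6-(tert-butyldimethylsilyloxy)-4-methyl-1-(triethylsilyloxy)hex-4-en-1-yl]-3-[(3Z)-5-(4-methoxybenzyloxy)-4-methylpent-3-en-1-yl]-7-methyl-6,7-dihydro-5H-oxepin-2-one | COc1ccc(COC/C(C)=C\CCC2=CCC[C@](C)([C@H](O[Si](CC)(CC)CC)CC/C(C)=C\CO[Si](C)(C)C(C)(C)C)OC2=O)cc1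
A4 | alternative 2 | (2Z,6Z,10R,11R,14Z)-16-(tert-butyldimethylsilyloxy)-6-iodo-1-(4-methoxybenzyloxy)-2,10,14-trimethyl-11-(triethylsilyloxy)hexadeca-2,6,14-trien-10-ol | COc1ccc(COC/C(C)=C\CC/C(I)=C/CC[C@@](C)(O)[C@H](O[Si](CC)(CC)CC)CC/C(C)=C\CO[Si](C)(C)C(C)(C)C)cc1
A5 | alternative 3 | (2Z)-5-{(7R)-7-[(1R,4Z)-6-(tert-butyldiphenylsilyloxy)-1-hydroxy-4-methylhex-4-en-1-yl]-7-methyl-2-oxo-6,7-dihydro-5H-oxepin-3-yl}-2-methylpent-2-en-1-yl acetate | CC(=O)OC/C(C)=C\CCC1=CCC[C@](C)([C@H](O)CC/C(C)=C\CO[Si](c2ccccc2)(c2ccccc2)C(C)(C)C)OC1=O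
A6 | alternative 3 | (2Z)-2-[(3Z)-5-acetoxy-4-methylpent-3-en-1-yl]-5-{(2S,3R)-3-[(3Z)-5-(tert-butyldiphenylsilyloxy)-3-methylpent-3-en-1-yl]-2-methyloxiran-2-yl}pent-2-enoic acid | CC(=O)OC/C(C)=C\CC/C(C(=O)O)=C/CC[C@]1(C)O[C@@H]1CC/C(C)=C\CO[Si](c1ccccc1)(c1ccccc1)C(C)(C)C
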